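## Analysis of the target

The target 28 is a longipinane-type sesquiterpenoid diester. Atom labels C1–C11 follow the ring atoms of the SMILES, from C1 (the tiglate carbinol) to C11 (the CMe2 carbon). A cyclobutane (C4, C5, C10, C9 in ring order) is bridged on one face by the enone unit C6(=O)–C7=C8(CH3) between C5 and C9, giving a bicyclo[3.1.1]heptenone. On the other face it is bridged by C3–C2–C1–C11 between C4 and C10, giving a bicyclo[4.1.1]octane.

There are six stereocentres. C4 (quaternary, methyl), C5, C9 and C10 are locked to one another by the two bridges and act as one stereochemical element. C3 (senecioate, R) and C1 (tiglate, R) are an anti-1,3 pair on the seven-membered ring, with the C3 oxygen on the C5/C6 side and the C1 oxygen on the C9/C8 side.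

Without C1 and C3 the core is nearly mirror-symmetric (C5/C9 and C6/C8 exchange), so the ring cannot be trusted to control C1 and C3. The stereochemical relay has to run from the chain to the ring.

Sensitive groups are the cyclobutane next to an enone (a cation at C8 or C4 opens or rearranges it), the β-acyloxy carbonyl pattern, and two conjugated esters that do not tolerate strong nucleophiles or reductants.

The feature that invites the strategy is this: the fifteen carbons form one linear head-to-tail isoprenoid chain, C10–C9–C8(CH3)–C7–C6–C5–C4(CH3)–C3–C2–C1–C11(CH3)2. It is folded by only three bonds, C10–C5, C9–C4 and C10–C11, and C10, the cyclobutane carbon that carries only H and C11, is the chain terminus. The three skeletal oxygens (on C6, C3, C1) sit where three C5 units join, so each can be the carbonyl of an aldol-type coupling.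

The hard part is the 1,3-bridged ("crossed") cyclobutane with its quaternary carbon. Enone–alkene photocycloadditions of 1,6-dienes close the fused mode, and polar closures would need substitution at neopentyl or tertiary carbon.

## Retrosynthetic reasoning

**Esters and C1.** The C1–O acyl bond is cut first, giving 26 and acid chloride 27. In 26 the C3–O acyl bond and the C1–H bond are cut together, back to β-hydroxy ketone 25 and aldehyde 3 (Evans–Tishchenko reduction). This is chosen because hydride delivery from a C3 hemiacetal gives exactly the anti relation of C1 and C3, and it tells the two oxygens apart without a protecting group. The forward step must reduce only the C1 ketone and leave the enone alone.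

**Enone.** The C6 carbonyl and the C7=C8 bond of 25 are traced through 24 to a C6 silyl ether and a C8 exocyclic methylene in 21. The gain is that C6 becomes a stereocentre of the open chain, where it can steer the key step, and is erased afterwards. The forward steps must unmask C6 selectively over C3, oxidise it, and move the alkene into conjugation (only C7 can enolise; C5 is a bridgehead).

**C10–H and C10–C11.** The hydrogen on C10 in 21 is traced to the tertiary oxalate 20. The C10–C11 bond of 20 is then cut to give cyclobutanone 17, through samarium aldolate 19 and samarium enolate 18. The cut is placed here because C10 is the one cyclobutane carbon that a ketene cycloaddition delivers as a carbonyl group. C11 can be made nucleophilic regiospecifically from the α-benzoyloxy ketone already in the chain. The forward reaction must close a seven-membered ring onto a strained ketone from its only reachable face and then remove the tertiary oxygen.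

**Key disconnection.** In 17 the bonds C10–C5 and C9–C4 are cut together, through vinylketene 16 and acid chloride 15, back to the open-chain acid 14. Both bonds end at the ketene unit C10=C9, so one event builds the cyclobutane, the six-membered ring, the quaternary C4 and the stereocentres C4, C5 and C9 from a chain that has only two stereocentres (C6 and C3).

**C2–C3.** Acid 14 is the protected form of aldol 11, which is cut at C2–C3 into enal 7 and silyl enol ether 10 (from 9, from 8). This sets C3 by catalyst control and brings in C1, C2, C11 and the latent C11 nucleophile.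

**C6–C7 and the C3 carbonyl.** Enal 7 comes from 5 by oxidation of the E methyl group, and 5 from 4. Compound 4 is cut at C6–C7 into silyl dienol ether 2 (from 1) and aldehyde 3, a vinylogous aldol addition that sets C6. The whole C15 chain therefore comes from three C5 units: 1, 3 and 8.

## Alternatives that were turned down

**Alternative 1:** the textbook cyclobutane construction, an enone–alkene [2+2] photocycloaddition.
- Disconnection: C4–C9 and C5–C10 inside a ten-membered 1,5-dienone A1, in which C5 and C9 are joined by only two atoms so that the rule of five gives the crossed adduct A2.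
- Forward key step: irradiation of A1 to A2, then a one-carbon ring enlargement that inserts C7 and adds the C8 methyl.
- Reason for rejection: A1 needs a medium-ring closure with two E alkenes, a quaternary carbon and two stereocentres, which costs more steps than the photoreaction saves. E/Z photoisomerisation in the medium ring would scramble the C4/C10 relation. C1 and C3 are far from both alkenes and would control the facial sense poorly. A2 still needs four to five steps to become the enone. An open-chain 1,6-diene version would close the fused bicyclo[3.2.0] mode.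

**Alternative 2:** chiral pool.
- Disconnection: (1R,5R)-verbenone A3 already holds C4–C10 with the correct absolute configuration; the four-carbon bridge is cut off at C2–C3 and C10–C11.
- Forward key step: oxidation of the anti methyl group of A3 to aldehyde A4, chain extension, then C–C bond formation at the cyclobutane methylene C10.
- Reason for rejection: the anti methyl group points away from every functional group of A3 (only the syn methyl is within reach of the enone). The C10–H bonds are strong cyclobutane C–H bonds with no directing group nearby. The new bond at C10 would have to be made to the fully substituted C11. Two undirected C–H functionalisations would carry all the risk and save no steps.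

**Alternative 3:** biomimetic cation–alkene closure.
- Disconnection: only C4–C9, leaving the bicyclo[5.4.0] tertiary alcohol A5.
- Forward key step: ionisation of A5 at C4 and attack of the C8=C9 alkene to close the cyclobutane, then loss of a proton from the C8 cation.
- Reason for rejection: closing a four-membered ring by cation–alkene addition is uphill by roughly the ring strain, and the resulting C8 cation reopens or undergoes Wagner–Meerwein shift to a bornane-type skeleton. Without an enzyme the C4 cation would mainly eliminate, and the β-oxygen at C3 retards its formation. A5 itself needs about ten steps.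

Key step: step 9

## Remarks before the steps

- Commercial availability: compounds 1, 3, 8 and 27 are taken as purchasable.
- Catalyst: "bisphosphoramide" means the chiral Lewis base pentane-1,5-diyl-bis{N-methyl-[N,N′-dimethyl-1,1′-binaphthyl-2,2′-diamine-N,N′-diyl]phosphoric triamide}, used with SiCl4. The (R,R) antipode is taken to deliver the nucleophile to the Re face of an aldehyde and the (S,S) antipode to the Si face.
- Locants: names of tricyclic compounds use the locants of tricyclo[5.4.0.0(2,8)]undecane. They map to the atom labels as: locant 1 = C5, 2 = C4, 3 = C3, 4 = C2, 5 = C1, 6 = C11, 7 = C10, 8 = C9, 9 = C8, 10 = C7, 11 = C6. In the open-chain compounds the carboxyl carbon is C10 and the chain runs C10, C9 … C1, C11.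

## Route

Step 1
Reactants: 1 tert-butyl 3-methylbut-2-enoate
Product: 2 tert-butyl[(1-tert-butoxy-3-methylbuta-1,3-dien-1-yl)oxy]dimethylsilane
Conditions: LiN(i-Pr)2, THF, −78 °C; TBSCl, DMPU, −78 °C to rt
Reagents that add atoms: tert-butyldimethylsilyl chloride, CC(C)(C)[Si](C)(C)Cl
Why: γ-Deprotonation of the 3-methylbut-2-enoate and O-silylation of the extended enolate is the standard entry to silyl dienol ethers; no stereocentre is formed and the ketene acetal geometry does not matter for step 2.

Step 2
Reactants: 2 silyl dienol ether; 3 3-methylbut-2-enal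
Product: 4 tert-butyl (2E,5S)-5-hydroxy-3,7-dimethylocta-2,6-dienoate
Conditions: SiCl4, (S,S)-bisphosphoramide (5 mol%), i-Pr2NEt (10 mol%), CH2Cl2, −78 °C; aq. NaHCO3
Reagents that add atoms: none
Why: Catalytic enantioselective vinylogous Mukaiyama aldol addition; the dienol ether reacts at its γ-carbon (C7) through the s-trans form, which gives the 2E enoate, and the catalyst antipode is chosen for Si-face attack on 3 so that C6 is S.

Step 3
Reactants: 4 tert-butyl (2E,5S)-5-hydroxy-3,7-dimethylocta-2,6-dienoate
Product: 5 tert-butyl (2E,5S)-3,7-dimethyl-5-(triethylsilyloxy)octa-2,6-dienoate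
Conditions: TESCl, imidazole, DMF, 0 °C to rt
Reagents that add atoms: triethylsilyl chloride, CC[Si](Cl)(CC)CC
Why: Routine silylation of a secondary allylic alcohol; the triethylsilyl group is chosen because it can later be removed in the presence of the tert-butyldimethylsilyl ether at C3.

Step 4
Reactants: 5 tert-butyl (2E,5S)-3,7-dimethyl-5-(triethylsilyloxy)octa-2,6-dienoate
Product: 7 tert-butyl (2E,5S,6E)-3,7-dimethyl-8-oxo-5-(triethylsilyloxy)octa-2,6-dienoate, via allylic alcohol 6 (not isolated)
Conditions: SeO2 (0.3 equiv), t-BuOOH, CH2Cl2, rt; then MnO2, CH2Cl2, rt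
Reagents that add atoms: selenium dioxide (oxygen relay), O=[Se]=O; tert-butyl hydroperoxide, CC(C)(C)OO
Why: Allylic oxidation with SeO2 (ene reaction then [2,3] shift) attacks the electron-rich trisubstituted alkene at the methyl group trans to the chain, which fixes the E geometry of C4=C5 needed in step 9; MnO2 takes the alcohol/aldehyde mixture to the enal, and the electron-poor enoate is untouched.

Step 5
Reactants: 8 3-hydroxy-3-methylbutan-2-one
Product: 9 2-methyl-3-oxobutan-2-yl benzoate
Conditions: BzCl, Et3N, DMAP (cat.), CH2Cl2, 40 °C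
Reagents that add atoms: benzoyl chloride, O=C(Cl)c1ccccc1
Why: DMAP-catalysed acylation of a tertiary alcohol; the benzoate is the leaving group that later unmasks C11 as a regiodefined enolate.

Step 6
Reactants: 9 2-methyl-3-oxobutan-2-yl benzoate
Product: 10 2-methyl-3-(trimethylsilyloxy)but-3-en-2-yl benzoate
Conditions: TMSOTf, Et3N, CH2Cl2, 0 °C
Reagents that add atoms: trimethylsilyl trifluoromethanesulfonate, C[Si](C)(C)OS(=O)(=O)C(F)(F)F
Why: Soft enolisation and O-silylation; the ketone can enolise only toward its methyl group, so a single silyl enol ether forms, and the conditions avoid a free enolate that could attack the benzoate.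

Step 7
Reactants: 7 tert-butyl (2E,5S,6E)-3,7-dimethyl-8-oxo-5-(triethylsilyloxy)octa-2,6-dienoate; 10 2-methyl-3-(trimethylsilyloxy)but-3-en-2-yl benzoate
Product: 11 tert-butyl (2E,5S,6E,8R)-11-(benzoyloxy)-8-hydroxy-3,7,11-trimethyl-10-oxo-5-(triethylsilyloxy)dodeca-2,6-dienoate
Conditions: SiCl4, (R,R)-bisphosphoramide (5 mol%), i-Pr2NEt (10 mol%), CH2Cl2, −78 °C; aq. NaHCO3
Reagents that add atoms: none
Why: Catalytic enantioselective Mukaiyama aldol addition of a methyl-ketone silyl enol ether to a conjugated aldehyde; the catalyst antipode is chosen for Re-face attack so that C3 is R, and the remote C6 centre (1,4 across the alkene) should not interfere.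

Step 8
Reactants: 11 tert-butyl (2E,5S,6E,8R)-11-(benzoyloxy)-8-hydroxy-3,7,11-trimethyl-10-oxo-5-(triethylsilyloxy)dodeca-2,6-dienoate
Product: 14 (2E,5S,6E,8R)-11-(benzoyloxy)-8-(tert-butyldimethylsilyloxy)-3,7,11-trimethyl-10-oxo-5-(triethylsilyloxy)dodeca-2,6-dienoic acid, via silyl ether 12 (not isolated), via silyl ester 13 (not isolated)
Conditions: TBSOTf, 2,6-lutidine, CH2Cl2, −78 °C; then TMSOTf, 0 °C to rt; then H2O (pH 4 buffer)
Reagents that add atoms: tert-butyldimethylsilyl trifluoromethanesulfonate, CC(C)(C)[Si](C)(C)OS(=O)(=O)C(F)(F)F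
Why: Silyl triflate/lutidine protects the C3 hydroxyl; the stronger TMSOTf then converts the tert-butyl ester into a trimethylsilyl ester with loss of 2-methylpropene, and water hydrolyses it, so the acid is freed without base, which the β-silyloxy ketone and the benzoate would not tolerate.

Step 9
Reactants: 14 (2E,5S,6E,8R)-11-(benzoyloxy)-8-(tert-butyldimethylsilyloxy)-3,7,11-trimethyl-10-oxo-5-(triethylsilyloxy)dodeca-2,6-dienoic acid
Product: 17 (5R)-5-(tert-butyldimethylsilyloxy)-2-methyl-5-[7-methyl-2-methylidene-6-oxo-4-(triethylsilyloxy)bicyclo[3.1.1]heptan-7-yl]-3-oxopentan-2-yl benzoate, via acid chloride 15 (not isolated), via vinylketene 16 (not isolated)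
Conditions: 1-chloro-N,N,2-trimethylprop-1-en-1-amine, CH2Cl2, 0 °C to rt; then slow addition to Et3N, toluene, 110 °C (0.005 M)
Reagents that add atoms: none
Why: Intramolecular vinylketene–alkene [2+2] cycloaddition, the reaction type by which α,β-unsaturated acid chlorides of the geranic and farnesic series are known to fold into bicyclo[3.1.1]heptan-6-ones. Et3N removes HCl from 15 across C10–C9–C8–CH3 (the methyl syn to the acyl group) to give vinylketene 16, whose electrophilic carbon C10 bonds first to C5, the less substituted alkene carbon, so that charge builds at the tertiary C4, which then bonds to C9 in a concerted but asynchronous event. The C10–C5 bond closes the six-membered ring C5–C6–C7–C8–C9–C10 and the C9–C4 bond closes the cyclobutane in the crossed (1,3-bridged) mode; the fused bicyclo[3.2.0] mode would need charge at the secondary C5 and is not expected. C5 and C9 are fixed by the bridged topology, and C4 follows from the E geometry of C4=C5 by suprafacial addition (methyl syn to the C6–C8 bridge, the C3 chain on the side of the new carbonyl, where the last ring must close). The absolute sense is set by C6: A(1,3) strain with the C4 methyl, which is cis to C6, holds H6 in the alkene plane, the tether can reach only one face, and the silyloxy group must point to the other, so 6S gives the 4,5,9 configuration of the target; C3 has only a hydrogen cis to it and should be a spectator. The step needs the ketene to react only with the C4=C5 alkene (ketone, benzoate and silyl ethers are inert to ketenes) and needs high dilution against ketene dimerisation, because two allylic silyloxy groups make this alkene a weaker nucleophile than in the parent cases. Deprotonation at C7 instead of the methyl group would give the endocyclic C7=C8 isomer, which converges on the same enone in step 12.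

Step 10
Reactants: 17 (5R)-5-(tert-butyldimethylsilyloxy)-2-methyl-5-[7-methyl-2-methylidene-6-oxo-4-(triethylsilyloxy)bicyclo[3.1.1]heptan-7-yl]-3-oxopentan-2-yl benzoate
Product: 20 methyl 3-(tert-butyldimethylsilyloxy)-2,6,6-trimethyl-9-methylidene-5-oxo-11-(triethylsilyloxy)tricyclo[5.4.0.0(2,8)]undecan-7-yl oxalate, via samarium enolate 18 (not isolated), via samarium aldolate 19 (not isolated)
Conditions: SmI2 (2.5 equiv), THF, −78 to −40 °C; then ClCOCO2Me, −78 to 0 °C
Reagents that add atoms: methyl chlorooxoacetate, COC(=O)C(=O)Cl
Why: SmI2 reduces the α-benzoyloxy ketone much faster than an unactivated ketone and expels benzoate, giving the trivalent samarium enolate at C11 only (Reformatsky-type generation); its aldol addition to the strained cyclobutanone C10, templated by samarium, closes the seven-membered ring from the only face the chain can reach, which fixes C10, and acylation of the aldolate in the same flask blocks retro-aldol cleavage and installs the radical leaving group.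

Step 11
Reactants: 20 methyl 3-(tert-butyldimethylsilyloxy)-2,6,6-trimethyl-9-methylidene-5-oxo-11-(triethylsilyloxy)tricyclo[5.4.0.0(2,8)]undecan-7-yl oxalate
Product: 21 3-(tert-butyldimethylsilyloxy)-2,6,6-trimethyl-9-methylidene-11-(triethylsilyloxy)tricyclo[5.4.0.0(2,8)]undecan-5-one
Conditions: Bu3SnH, AIBN (cat.), toluene, 110 °C
Reagents that add atoms: none
Why: Barton-type radical deoxygenation of a tertiary alcohol as its methyl oxalate; the C10 radical can take hydrogen only on its outer face, so the configuration at C10 is dictated by the cage, and hydrogen transfer from the stannane should outrun opening of the cyclobutyl radical.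

Step 12
Reactants: 21 3-(tert-butyldimethylsilyloxy)-2,6,6-trimethyl-9-methylidene-11-(triethylsilyloxy)tricyclo[5.4.0.0(2,8)]undecan-5-one
Product: 24 3-(tert-butyldimethylsilyloxy)-2,6,6,9-tetramethyltricyclo[5.4.0.0(2,8)]undec-9-ene-5,11-dione, via alcohol 22 (not isolated), via methylene ketone 23 (not isolated)
Conditions: IBX, DMSO, rt to 40 °C; then DBU (cat.), CH2Cl2, rt
Reagents that add atoms: none
Why: IBX in DMSO cleaves triethylsilyl ethers while leaving tert-butyldimethylsilyl ethers and then oxidises the freed C6 alcohol; the β,γ-unsaturated ketone isomerises into conjugation through the C7 enolate (C5 is a bridgehead and cannot enolise), which gives the C6(=O)–C7=C8(CH3) enone and erases the C6 stereocentre.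

Step 13
Reactants: 24 3-(tert-butyldimethylsilyloxy)-2,6,6,9-tetramethyltricyclo[5.4.0.0(2,8)]undec-9-ene-5,11-dione
Product: 25 3-hydroxy-2,6,6,9-tetramethyltricyclo[5.4.0.0(2,8)]undec-9-ene-5,11-dione
Conditions: HF·pyridine, pyridine, THF, 0 °C to rt
Reagents that add atoms: none
Why: Buffered fluoride removes the hindered silyl ether at C3 under mildly acidic conditions, which avoids retro-aldol cleavage or elimination of the β-hydroxy ketone.

Step 14
Reactants: 25 3-hydroxy-2,6,6,9-tetramethyltricyclo[5.4.0.0(2,8)]undec-9-ene-5,11-dione; 3 3-methylbut-2-enal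
Product: 26 5-hydroxy-2,6,6,9-tetramethyl-11-oxotricyclo[5.4.0.0(2,8)]undec-9-en-3-yl 3-methylbut-2-enoate
Conditions: SmI2 (0.3 equiv), 3 (6 equiv), THF, −10 °C
Reagents that add atoms: none
Why: Evans–Tishchenko reduction; the samarium-bound hemiacetal of the C3 hydroxyl with 3 transfers its hydride through a six-membered transition state to the face of the C1 ketone that is syn to the C3 oxygen, so C1 is formed R (anti to C3), and the oxidised aldehyde stays on the C3 oxygen as the 3-methylbut-2-enoate; the enone has no β-hydroxyl and should not be reduced.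

Step 15
Reactants: 26 5-hydroxy-2,6,6,9-tetramethyl-11-oxotricyclo[5.4.0.0(2,8)]undec-9-en-3-yl 3-methylbut-2-enoate; 27 (E)-2-methylbut-2-enoyl chloride
Product: 28 2,6,6,9-tetramethyl-3-(3-methylbut-2-enoyloxy)-11-oxotricyclo[5.4.0.0(2,8)]undec-9-en-5-yl (E)-2-methylbut-2-enoate
Conditions: Et3N, DMAP, CH2Cl2, 40 °C
Reagents that add atoms: none
Why: DMAP-catalysed acylation of the remaining, hindered C1 hydroxyl; the E-configured acyl chloride is configurationally stable under these conditions and no stereocentre is touched.

## Compound list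

1 | tert-butyl 3-methylbut-2-enoate | CC(C)=CC(=O)OC(C)(C)C | starting material
2 | tert-butyl[(1-tert-butoxy-3-methylbuta-1,3-dien-1-yl)oxy]dimethylsilane (ketene acetal geometry not controlled) | C=C(C)C=C(OC(C)(C)C)O[Si](C)(C)C(C)(C)C | intermediate
3 | 3-methylbut-2-enal | CC(C)=CC=O | starting material
4 | tert-butyl (2E,5S)-5-hydroxy-3,7-dimethylocta-2,6-dienoate | CC(C)(C)OC(=O)/C=C(C)/C[C@H](O)C=C(C)C | intermediate
5 | tert-butyl (2E,5S)-3,7-dimethyl-5-(triethylsilyloxy)octa-2,6-dienoate | CC(C)(C)OC(=O)/C=C(C)/C[C@H](O[Si](CC)(CC)CC)C=C(C)C | intermediate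
6 | tert-butyl (2E,5S,6E)-8-hydroxy-3,7-dimethyl-5-(triethylsilyloxy)octa-2,6-dienoate (not isolated) | CC(C)(C)OC(=O)/C=C(C)/C[C@H](O[Si](CC)(CC)CC)/C=C(C)/CO | intermediate
7 | tert-butyl (2E,5S,6E)-3,7-dimethyl-8-oxo-5-(triethylsilyloxy)octa-2,6-dienoate | CC(C)(C)OC(=O)/C=C(C)/C[C@H](O[Si](CC)(CC)CC)/C=C(C)/C=O | intermediate
8 | 3-hydroxy-3-methylbutan-2-one | CC(=O)C(C)(C)O | starting material
9 | 2-methyl-3-oxobutan-2-yl benzoate | CC(=O)C(C)(C)OC(=O)c1ccccc1 | intermediate
10 | 2-methyl-3-(trimethylsilyloxy)but-3-en-2-yl benzoate | C=C(O[Si](C)(C)C)C(C)(C)OC(=O)c1ccccc1 | intermediate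
11 | tert-butyl (2E,5S,6E,8R)-11-(benzoyloxy)-8-hydroxy-3,7,11-trimethyl-10-oxo-5-(triethylsilyloxy)dodeca-2,6-dienoate | CC(C)(C)OC(=O)/C=C(C)/C[C@H](O[Si](CC)(CC)CC)/C=C(C)/[C@H](O)CC(=O)C(C)(C)OC(=O)c1ccccc1 | intermediate
12 | tert-butyl ester of 14, i.e. the 8-(tert-butyldimethylsilyl) ether of 11 (not isolated) | CC(C)(C)OC(=O)/C=C(C)/C[C@H](O[Si](CC)(CC)CC)/C=C(C)/[C@H](O[Si](C)(C)C(C)(C)C)CC(=O)C(C)(C)OC(=O)c1ccccc1 | intermediate
13 | trimethylsilyl ester of 14 (not isolated) | C[Si](C)(C)OC(=O)/C=C(C)/C[C@H](O[Si](CC)(CC)CC)/C=C(C)/[C@H](O[Si](C)(C)C(C)(C)C)CC(=O)C(C)(C)OC(=O)c1ccccc1 | intermediate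
14 | (2E,5S,6E,8R)-11-(benzoyloxy)-8-(tert-butyldimethylsilyloxy)-3,7,11-trimethyl-10-oxo-5-(triethylsilyloxy)dodeca-2,6-dienoic acid | OC(=O)/C=C(C)/C[C@H](O[Si](CC)(CC)CC)/C=C(C)/[C@H](O[Si](C)(C)C(C)(C)C)CC(=O)C(C)(C)OC(=O)c1ccccc1 | intermediate
15 | acid chloride of 14 (not isolated) | ClC(=O)/C=C(C)/C[C@H](O[Si](CC)(CC)CC)/C=C(C)/[C@H](O[Si](C)(C)C(C)(C)C)CC(=O)C(C)(C)OC(=O)c1ccccc1 | intermediate
16 | vinylketene, (5S,6E,8R)-11-(benzoyloxy)-8-(tert-butyldimethylsilyloxy)-7,11-dimethyl-3-methylidene-5-(triethylsilyloxy)dodeca-1,6-diene-1,10-dione (not isolated) | O=C=CC(=C)C[C@H](O[Si](CC)(CC)CC)/C=C(C)/[C@H](O[Si](C)(C)C(C)(C)C)CC(=O)C(C)(C)OC(=O)c1ccccc1 | intermediate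
17 | (5R)-5-(tert-butyldimethylsilyloxy)-2-methyl-5-[7-methyl-2-methylidene-6-oxo-4-(triethylsilyloxy)bicyclo[3.1.1]heptan-7-yl]-3-oxopentan-2-yl benzoate; ring centres C4, C5, C9 as in 28, C6 S, methyl on C4 syn to the C6–C8 bridge | O=C(OC(C)(C)C(=O)C[C@@H](O[Si](C)(C)C(C)(C)C)[C@@]1(C)[C@@H]2[C@@H](O[Si](CC)(CC)CC)CC(=C)[C@H]1C2=O)c3ccccc3 | intermediate
18 | diiodosamarium enolate formed from 17 by loss of benzoate, enolate carbon C11 (not isolated) | CC(C)=C(O[Sm](I)I)C[C@@H](O[Si](C)(C)C(C)(C)C)[C@@]1(C)[C@@H]2[C@@H](O[Si](CC)(CC)CC)CC(=C)[C@H]1C2=O | intermediate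
19 | diiodosamarium alkoxide of the tricyclic aldol, oxygen on C10 (not isolated) | O=C1C[C@@H](O[Si](C)(C)C(C)(C)C)[C@@]2(C)[C@@H]3[C@@H](O[Si](CC)(CC)CC)CC(=C)[C@H]2[C@]3(O[Sm](I)I)C1(C)C | intermediate
20 | methyl 3-(tert-butyldimethylsilyloxy)-2,6,6-trimethyl-9-methylidene-5-oxo-11-(triethylsilyloxy)tricyclo[5.4.0.0(2,8)]undecan-7-yl oxalate; ring centres as in 28 | O=C1C[C@@H](O[Si](C)(C)C(C)(C)C)[C@@]2(C)[C@@H]3[C@@H](O[Si](CC)(CC)CC)CC(=C)[C@H]2[C@]3(OC(=O)C(=O)OC)C1(C)C | intermediate
21 | 3-(tert-butyldimethylsilyloxy)-2,6,6-trimethyl-9-methylidene-11-(triethylsilyloxy)tricyclo[5.4.0.0(2,8)]undecan-5-one; ring centres as in 28 | O=C1C[C@@H](O[Si](C)(C)C(C)(C)C)[C@@]2(C)[C@@H]3[C@@H](O[Si](CC)(CC)CC)CC(=C)[C@H]2[C@@H]3C1(C)C | intermediate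
22 | 11-hydroxy compound from 21 by loss of the triethylsilyl group (not isolated) | O=C1C[C@@H](O[Si](C)(C)C(C)(C)C)[C@@]2(C)[C@@H]3[C@@H](O)CC(=C)[C@H]2[C@@H]3C1(C)C | intermediate
23 | 3-(tert-butyldimethylsilyloxy)-2,6,6-trimethyl-9-methylidenetricyclo[5.4.0.0(2,8)]undecane-5,11-dione (not isolated) | O=C1C[C@@H](O[Si](C)(C)C(C)(C)C)[C@@]2(C)[C@@H]3C(=O)CC(=C)[C@H]2[C@@H]3C1(C)C | intermediate
24 | 3-(tert-butyldimethylsilyloxy)-2,6,6,9-tetramethyltricyclo[5.4.0.0(2,8)]undec-9-ene-5,11-dione | O=C1C[C@@H](O[Si](C)(C)C(C)(C)C)[C@@]2(C)[C@@H]3C(=O)C=C(C)[C@H]2[C@@H]3C1(C)C | intermediate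
25 | 3-hydroxy-2,6,6,9-tetramethyltricyclo[5.4.0.0(2,8)]undec-9-ene-5,11-dione | O=C1C[C@@H](O)[C@@]2(C)[C@@H]3C(=O)C=C(C)[C@H]2[C@@H]3C1(C)C | intermediate
26 | 5-hydroxy-2,6,6,9-tetramethyl-11-oxotricyclo[5.4.0.0(2,8)]undec-9-en-3-yl 3-methylbut-2-enoate | O[C@@H]1C[C@@H](OC(=O)C=C(C)C)[C@@]2(C)[C@@H]3C(=O)C=C(C)[C@H]2[C@@H]3C1(C)C | intermediate
27 | (E)-2-methylbut-2-enoyl chloride | C/C=C(\C)C(=O)Cl | starting material
28 | 2,6,6,9-tetramethyl-3-(3-methylbut-2-enoyloxy)-11-oxotricyclo[5.4.0.0(2,8)]undec-9-en-5-yl (E)-2-methylbut-2-enoate (CNP0257816.1) | C/C=C(\C)C(=O)O[C@@H]1C[C@@H](OC(=O)C=C(C)C)[C@@]2(C)[C@@H]3C(=O)C=C(C)[C@H]2[C@@H]3C1(C)C | target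

## Step count and the least certain steps

Total: 15 steps. Longest linear sequence: 13 steps (steps 1–4 and 7–15, from 1); steps 5 and 6 prepare the side fragment 10.

**Step 9 (key step).** The most likely failure is that ketene dimerisation and oligomerisation outrun the cycloaddition, because the C4=C5 alkene carries two allylic silyloxy groups and is a weaker nucleophile than in the unsubstituted precedents. A lesser risk is partial closure in the fused mode. The fallback changes the electrophile from a ketene to a keteniminium ion. It sets out from 14, which would be converted through 15 and dimethylamine into the N,N-dimethylamide F1. Activation of the amide with Tf2O and 2,6-di-tert-butylpyridine in hot 1,2-dichloroethane should give the far more electrophilic vinylketeniminium ion, which should close the same two bonds under the same C6 control to the cyclobutaniminium triflate F2. Hydrolysis with aqueous NaHCO3 returns to the route at 17.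

**Step 10.** The samarium enolate may be protonated before it cyclises, or the crowded aldol may revert before the alkoxide is acylated; either way the seven-membered ring is lost. The fallback separates enolate formation from ring closure. It sets out from 17: reduction with SmI2 in the presence of Me3SiCl would trap the enolate as the isolable trimethylsilyl enol ether F3. An intramolecular Mukaiyama aldol addition (TiCl4, CH2Cl2, −78 °C) would then give the tricyclic β-hydroxy ketone F4. Acylation of F4 with methyl chlorooxoacetate and DMAP comes back to the route at 20.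

**Step 14.** The unsaturated aldehyde 3 may be consumed by reductive coupling at samarium, or hemiacetal formation at the hindered C3 hydroxyl may be slow, so that conversion stalls or the acyl group migrates. The fallback separates reduction from acylation. It sets out from 25: Saksena–Evans reduction with Me4NBH(OAc)3 (acetic acid/acetonitrile, −30 °C) delivers hydride from the C3 oxygen and should give the anti-diol F5. The less hindered C3 hydroxyl of F5 (the C1 hydroxyl is flanked by the CMe2 group) would then be acylated selectively with 3-methylbut-2-enoyl chloride and pyridine at low temperature, which comes back to the route at 26.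

**Step 4.** The acidic selenium species may cleave the triethylsilyl ether, or oxidation may stop at mixed oxidation levels and touch other allylic positions, which lowers the yield of 7. The fallback replaces C–H oxidation by a two-carbon exchange at the alkene. It sets out from 5: ozonolysis of the electron-rich C4=C5 alkene (the enoate is much less reactive), with Me2S work-up, would give the α-silyloxy aldehyde F6. An E-selective Wittig reaction of F6 with 2-(triphenylphosphoranylidene)propanal comes back to the route at 7.

## Further compounds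

F1 | step 9 | N,N-dimethylamide of 14 | CN(C)C(=O)/C=C(C)/C[C@H](O[Si](CC)(CC)CC)/C=C(C)/[C@H](O[Si](C)(C)C(C)(C)C)CC(=O)C(C)(C)OC(=O)c1ccccc1
F2 | step 9 | N,N-dimethyl cyclobutaniminium trifluoromethanesulfonate corresponding to 17 (C10=N in place of C10=O) | O=C(OC(C)(C)C(=O)C[C@@H](O[Si](C)(C)C(C)(C)C)[C@@]1(C)[C@@H]2[C@@H](O[Si](CC)(CC)CC)CC(=C)[C@H]1C2=[N+](C)C)c3ccccc3.[O-]S(=O)(=O)C(F)(F)F
F3 | step 10 | trimethylsilyl enol ether (C1–O–Si, C1=C11) of the debenzoyloxylated ketone derived from 17 | CC(C)=C(O[Si](C)(C)C)C[C@@H](O[Si](C)(C)C(C)(C)C)[C@@]1(C)[C@@H]2[C@@H](O[Si](CC)(CC)CC)CC(=C)[C@H]1C2=O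
F4 | step 10 | 3-(tert-butyldimethylsilyloxy)-7-hydroxy-2,6,6-trimethyl-9-methylidene-11-(triethylsilyloxy)tricyclo[5.4.0.0(2,8)]undecan-5-one | O=C1C[C@@H](O[Si](C)(C)C(C)(C)C)[C@@]2(C)[C@@H]3[C@@H](O[Si](CC)(CC)CC)CC(=C)[C@H]2[C@]3(O)C1(C)C
F5 | step 14 | 3,5-dihydroxy-2,6,6,9-tetramethyltricyclo[5.4.0.0(2,8)]undec-9-en-11-one (anti-diol) | O[C@@H]1C[C@@H](O)[C@@]2(C)[C@@H]3C(=O)C=C(C)[C@H]2[C@@H]3C1(C)C
F6 | step 4 | tert-butyl (2E,5S)-3-methyl-6-oxo-5-(triethylsilyloxy)hex-2-enoate | CC(C)(C)OC(=O)/C=C(C)/C[C@H](O[Si](CC)(CC)CC)C=O
A1 | alternative 1 | (2E,4R,6R,8E)-4,6-bis(tert-butyldimethylsilyloxy)-3,7,7-trimethylcyclodeca-2,8-dien-1-one | O=C1/C=C(C)/[C@H](O[Si](C)(C)C(C)(C)C)C[C@@H](O[Si](C)(C)C(C)(C)C)C(C)(C)/C=C/C1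
A2 | alternative 1 | crossed photoadduct of A1, a tricyclo[4.4.0.0(2,7)]decanone with the cyclobutane of the target | CC(C)(C)[Si](C)(C)O[C@@H]1C[C@@H](O[Si](C)(C)C(C)(C)C)[C@@]2(C)[C@@H]3C(=O)C[C@H]2[C@@H]3C1(C)C
A3 | alternative 2 | (1R,5R)-verbenone | CC1(C)[C@@H]2C(=O)C=C(C)[C@H]1C2
A4 | alternative 2 | verbenone with the anti methyl group oxidised to the aldehyde | O=C[C@@]1(C)[C@@H]2C(=O)C=C(C)[C@H]1C2
A5 | alternative 3 | bicyclo[5.4.0]undecene tertiary alcohol (hydroxyl on C4, alkene C8=C9, silyl ethers on C1 and C3) | CC(C)(C)[Si](C)(C)O[C@@H]1C[C@@H](O[Si](C)(C)C(C)(C)C)[C@](C)(O)[C@@H]2CCC(C)=C[C@@H]2C1(C)C
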